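In a one-step world every first end group would meet one fate and the examiner would ask how fast; here there are two fates, so the examiner asks how the first end groups divide between them.

- alder: first end groups 0.010 M; second end groups 10.0 mM; temperature 110 °C; time 25 min
- cedar: first end groups 0.010 M; second end groups 10.0 mM; temperature 90 °C; time 25 min

    first end groups + second end groups → rings, rate k1*[first end groups] as long as [second end groups] is above zero (k1 = 0.032 /min, Ea1 = 98.0 kJ/mol)
    first end groups + second end groups → links (k2 = 4.7 /M/min, Ea2 = 55.0 kJ/mol)
    second end groups + links ⇌ idle adduct, settled at all times (K3 = 53 /M, ΔH3 = −27.0 kJ/mol)
    (constants at 90 °C)

- links is meant together with its idle adduct
- the list of constants is for 90 °C, to be carried to other temperatures by the activation energies and enthalpies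

- which of the two there is more of at the end, alder (links / rings)
- which of the two there is more of at the end, cedar (links / rings)
- how much links is there at the end, in percent of the first end groups charged: alder
- how much links is there at the end, in percent of the first end groups charged: cedar

What do you compute first? Both steps consume first end groups, so [first end groups] cancels from the ratio of their rates, and the ring step over the link step is the ratio of their constants over [second end groups]. That ratio of constants is 6.81 mM at 90 °C, and the difference of activation energies carries it to 14.3 mM at 110 °C; call this the crossover level, the [second end groups] at which the two steps run equally fast.

Which flask favours rings? In alder the charge of 10.0 mM lies below the crossover level, so rings lead from the start. In cedar it lies above, and the selectivity factor, [second end groups] over the crossover level, starts at 1.47 in favour of links.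

So cedar ends with more links? Not from that alone, since [second end groups] falls during the run, on my reckoning below to 2.48 mM, which is under its crossover level of 6.81 mM. Each second end group consumed by the two steps goes to links with the share [second end groups]/([second end groups] + crossover level), which integrates to: links = drop in [second end groups] − crossover level × ln((charge + crossover level)/(end value + crossover level)).

And the numbers? In alder the ring constant of 0.174 /min is by itself enough to take nearly all of the first end groups in 25 min, so I run the formula to the end and get 24.2% links, the rest rings. In cedar I let the equal charges fall together, which on this reckoning leaves the 2.48 mM at 25 min, and I get 34.8% links against 40.4% rings.

What about the idle adduct? On my end figures for cedar it holds 0.458 mM, less than the 2.48 mM of second end groups. I treat it as a correction that lowers free [second end groups], and I read my link figure for cedar as high.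

The forecast names rings for alder and rings for cedar, with 23% and 33% links, on this ground: “Rings win in both runs because their first-order step has the higher activation energy”.

The simulation gives rings ahead in alder, 75.7% against 23.6% links, and rings ahead in cedar, 40.9% against 33.2% links, so my link figures stand 0.6 percentage points higher in alder and 1.6 points higher in cedar. A neighbour of alder is charged with 0.017 M of second end groups, 1.70 equiv, which starts above the crossover level of 14.3 mM. With first end groups now the limiting reagent, I let [second end groups] drop by 0.010 M in this neighbour, and the same formula gives 45.0% links. That neighbour ends with 43.5% links, with 0.13% of its first end groups left.

The constants were set for the occasion; the rest is arithmetic.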